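**Plan**
- Retrosynthesis: cut first the four aryl O–MOM bonds and step C1 back from ketone to carbinol; then cut the C1–C2 bond between the benzoyl carbon of ring A and the carbinol carbon; then the C–CHO and C–prenyl bonds of ring A; last the carbamate C–O bond on the ring-B half.
- Forward: ring A (resorcinol) is prenylated between its two oxygens and then formylated by two directed ortho-lithiations. The ring-B (catechol) arylacetate becomes a 2-arylethyl N,N-diisopropylcarbamate. The halves are joined at C1–C2, then carbamate cleavage, benzylic oxidation and global MOM removal finish the chain. No ring is formed.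
- Enabling feature: C2 is an oxygen-bearing CH next to the ring-B CH2, so it can come from the O–CH2 group of a 2-arylethyl carbamate, whose two enantiotopic hydrogens s-BuLi/(−)-sparteine can tell apart. C1 is the carbonyl carbon on ring A with no α-hydrogen on that side, so it can arrive as a non-enolisable benzaldehyde.
- Stereochemistry: the only stereocentre (C2, R) is set in the joining step by removal of the pro-S hydrogen and retentive addition to the aldehyde. The C1 carbinol centre formed alongside is temporary and is erased by oxidation.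

Key step: step 7

Remark: the configuration at C2 encoded in the SMILES is R; the route is planned for that enantiomer.

**Route**

Step 1
Reactants: 1 resorcinol
Product: 2 1,3-bis(methoxymethoxy)benzene
Conditions: MOMCl (2.5 equiv), i-Pr2NEt (3 equiv), CH2Cl2, 0 °C → rt
Reagents that add atoms: chloromethyl methyl ether, COCCl
Why: Williamson-type O-alkylation of both phenols gives the bis-MOM ether, whose acetal oxygens direct the two lithiations that follow and which is removable at the end under mild acid.

Step 2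
Reactants: 2 1,3-bis(methoxymethoxy)benzene
Product: 4 1,3-bis(methoxymethoxy)-2-(3-methylbut-2-en-1-yl)benzene, via 2,6-bis(methoxymethoxy)phenyllithium 3 (not isolated)
Conditions: n-BuLi (1.1 equiv), THF, 0 °C → rt; CuBr·SMe2 (10 mol %), prenyl bromide (1.2 equiv), −78 °C → rt
Reagents that add atoms: prenyl bromide (1-bromo-3-methylbut-2-ene), CC(C)=CCBr
Why: Directed ortho-metalation takes place at the ring position flanked by both OMOM groups (cooperative coordination), and copper-catalysed SN2 allylation of the aryllithium should give the linear prenyl arene.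

Step 3
Reactants: 4 1,3-bis(methoxymethoxy)-2-(3-methylbut-2-en-1-yl)benzene
Product: 7 2,4-bis(methoxymethoxy)-3-(3-methylbut-2-en-1-yl)benzaldehyde, via aryllithium 5 (not isolated), via lithium hemiaminal alkoxide 6 (not isolated)
Conditions: n-BuLi (1.2 equiv), TMEDA (1.2 equiv), THF, −20 → 0 °C; DMF (2 equiv), −78 °C → rt; H2O
Reagents that add atoms: N,N-dimethylformamide, CN(C)C=O
Why: A second directed ortho-metalation next to an OMOM group followed by formylation with DMF (Bouveault aldehyde synthesis) places the CHO group ortho to one oxygen and para to the other, the chelated base being expected to lithiate the ring faster than the allylic–benzylic CH2.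

Step 4
Reactants: 8 methyl 2-(3,4-dihydroxyphenyl)acetate
Product: 9 methyl 2-[3,4-bis(methoxymethoxy)phenyl]acetate
Conditions: MOMCl (2.5 equiv), i-Pr2NEt (3 equiv), CH2Cl2, 0 °C → rt
Reagents that add atoms: chloromethyl methyl ether, COCCl
Why: Williamson-type O-alkylation protects the catechol as base-stable acetals that survive hydride and organolithium reagents and leave together with the ring-A MOM groups in the last step.

Step 5
Reactants: 9 methyl 2-[3,4-bis(methoxymethoxy)phenyl]acetate
Product: 10 2-[3,4-bis(methoxymethoxy)phenyl]ethan-1-ol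
Conditions: LiAlH4 (1.2 equiv), THF, 0 °C; aqueous NaOH work-up
Reagents that add atoms: none
Why: Hydride reduction of the ester to the primary alcohol leaves the aryl MOM ethers untouched.

Step 6
Reactants: 10 2-[3,4-bis(methoxymethoxy)phenyl]ethan-1-ol
Product: 11 2-[3,4-bis(methoxymethoxy)phenyl]ethyl N,N-di(propan-2-yl)carbamate
Conditions: i-Pr2NCOCl (1.2 equiv), Et3N (1.5 equiv), DMAP (cat.), CH2Cl2, reflux
Reagents that add atoms: N,N-diisopropylcarbamoyl chloride, CC(C)N(C(C)C)C(=O)Cl
Why: O-carbamoylation of the primary alcohol installs the hindered carbamate that resists attack by s-BuLi and directs and stabilises the α-lithiation in the next step.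

Step 7
Reactants: 11 2-[3,4-bis(methoxymethoxy)phenyl]ethyl N,N-di(propan-2-yl)carbamate; 7 2,4-bis(methoxymethoxy)-3-(3-methylbut-2-en-1-yl)benzaldehyde
Product: 13 (2R)-1-[2,4-bis(methoxymethoxy)-3-(3-methylbut-2-en-1-yl)phenyl]-3-[3,4-bis(methoxymethoxy)phenyl]-1-hydroxypropan-2-yl N,N-di(propan-2-yl)carbamate (both C1 epimers), via (S)-α-lithiated carbamate 12 (not isolated)
Conditions: 11 (1.3 equiv), s-BuLi (1.3 equiv), (−)-sparteine (1.3 equiv), Et2O, −78 °C, 5 h; 7 (1.0 equiv) in Et2O, −78 °C, 2 h; H2O, −78 °C → rt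
Reagents that add atoms: none
Why: The s-BuLi·(−)-sparteine complex binds the carbamate C=O and removes the pro-S hydrogen of the O–CH2 group, giving the dipole-stabilised, chelated and configurationally stable (S)-α-lithio carbamate 12, which adds to the aldehyde carbon of 7 with retention at the carbanion carbon and so forms the C1–C2 bond. The closest known reaction type is the (−)-sparteine-mediated asymmetric deprotonation of O-alkyl N,N-diisopropylcarbamates followed by carbonyl addition with retention. No ring is closed. The C2 stereocentre is controlled by the chiral diamine and should come out R (the same sense that gives (R)-2-hydroxy acids on carboxylation), while the C1 carbinol centre forms as an epimer mixture that does not matter because step 9 oxidises it. The step needs α-lithiation to win over lithiation of ring B next to an OMOM group and over benzylic deprotonation, which the carbamate-directed pre-complex, the low temperature in Et2O and the small excess of base should secure. Addition to the C=O group rather than deprotonation of the prenyl CH2 is secured by the fast reaction of the non-enolisable aldehyde at −78 °C, and any O→O carbamoyl shift in the lithium alkoxide would be harmless since both isomers give the same diol in step 8.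

Step 8
Reactants: 13 (2R)-1-[2,4-bis(methoxymethoxy)-3-(3-methylbut-2-en-1-yl)phenyl]-3-[3,4-bis(methoxymethoxy)phenyl]-1-hydroxypropan-2-yl N,N-di(propan-2-yl)carbamate
Product: 14 (2R)-1-[2,4-bis(methoxymethoxy)-3-(3-methylbut-2-en-1-yl)phenyl]-3-[3,4-bis(methoxymethoxy)phenyl]propane-1,2-diol (both C1 epimers)
Conditions: LiAlH4 (5 equiv), THF, reflux; aqueous Rochelle salt work-up
Reagents that add atoms: none
Why: Hydride reduction of the carbamate is the standard way to release the alcohol from a hindered N,N-diisopropylcarbamate, and it should leave the aryl MOM ethers, the trisubstituted olefin and the configuration at C2 untouched.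

Step 9
Reactants: 14 (2R)-1-[2,4-bis(methoxymethoxy)-3-(3-methylbut-2-en-1-yl)phenyl]-3-[3,4-bis(methoxymethoxy)phenyl]propane-1,2-diol
Product: 15 (2R)-1-[2,4-bis(methoxymethoxy)-3-(3-methylbut-2-en-1-yl)phenyl]-3-[3,4-bis(methoxymethoxy)phenyl]-2-hydroxypropan-1-one
Conditions: DDQ (1.2 equiv), NaHCO3 (solid), CH2Cl2, 0 °C → rt
Reagents that add atoms: none
Why: DDQ dehydrogenation of a benzylic alcohol by hydride abstraction from C1–H, which the ortho- and para-alkoxy groups of ring A strongly assist, should oxidise only the C1 carbinol, converge both epimers to one ketol and leave the non-benzylic C2–OH and its configuration alone under these buffered, non-enolising conditions.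

Step 10
Reactants: 15 (2R)-1-[2,4-bis(methoxymethoxy)-3-(3-methylbut-2-en-1-yl)phenyl]-3-[3,4-bis(methoxymethoxy)phenyl]-2-hydroxypropan-1-one
Product: 16 (2R)-1-[2,4-dihydroxy-3-(3-methylbut-2-en-1-yl)phenyl]-3-(3,4-dihydroxyphenyl)-2-hydroxypropan-1-one (CNP0408242.1)
Conditions: aq HCl (3 M)–MeOH (1:4), rt → 40 °C, Ar
Reagents that add atoms: none
Why: Acid-catalysed acetal solvolysis (transacetalisation to methanol) removes the four aryl MOM ethers under the mild conditions customary for prenylated polyphenols, where the dilute acid should neither add a phenol across the prenyl olefin nor enolise the ketol at C2.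

**Compound list**

1 | resorcinol (benzene-1,3-diol) | Oc1cccc(O)c1 | starting material
2 | 1,3-bis(methoxymethoxy)benzene | COCOc1cccc(OCOC)c1 | intermediate
3 | 2,6-bis(methoxymethoxy)phenyllithium | [Li]c1c(OCOC)cccc1OCOC | intermediate (not isolated)
4 | 1,3-bis(methoxymethoxy)-2-(3-methylbut-2-en-1-yl)benzene | COCOc1cccc(OCOC)c1CC=C(C)C | intermediate
5 | [2,4-bis(methoxymethoxy)-3-(3-methylbut-2-en-1-yl)phenyl]lithium | [Li]c1ccc(OCOC)c(CC=C(C)C)c1OCOC | intermediate (not isolated)
6 | lithium [2,4-bis(methoxymethoxy)-3-(3-methylbut-2-en-1-yl)phenyl](dimethylamino)methanolate | [Li]OC(N(C)C)c1ccc(OCOC)c(CC=C(C)C)c1OCOC | intermediate (not isolated)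
7 | 2,4-bis(methoxymethoxy)-3-(3-methylbut-2-en-1-yl)benzaldehyde | O=Cc1ccc(OCOC)c(CC=C(C)C)c1OCOC | intermediate
8 | methyl 2-(3,4-dihydroxyphenyl)acetate | COC(=O)Cc1ccc(O)c(O)c1 | starting material
9 | methyl 2-[3,4-bis(methoxymethoxy)phenyl]acetate | COC(=O)Cc1ccc(OCOC)c(OCOC)c1 | intermediate
10 | 2-[3,4-bis(methoxymethoxy)phenyl]ethan-1-ol | OCCc1ccc(OCOC)c(OCOC)c1 | intermediate
11 | 2-[3,4-bis(methoxymethoxy)phenyl]ethyl N,N-di(propan-2-yl)carbamate | CC(C)N(C(C)C)C(=O)OCCc1ccc(OCOC)c(OCOC)c1 | intermediate
12 | (1S)-2-[3,4-bis(methoxymethoxy)phenyl]-1-lithioethyl N,N-di(propan-2-yl)carbamate (as its (−)-sparteine complex) | [Li][C@H](OC(=O)N(C(C)C)C(C)C)Cc1ccc(OCOC)c(OCOC)c1 | intermediate (not isolated)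
13 | (2R)-1-[2,4-bis(methoxymethoxy)-3-(3-methylbut-2-en-1-yl)phenyl]-3-[3,4-bis(methoxymethoxy)phenyl]-1-hydroxypropan-2-yl N,N-di(propan-2-yl)carbamate (both C1 epimers) | CC(C)=CCc1c(OCOC)ccc(C(O)[C@H](OC(=O)N(C(C)C)C(C)C)Cc2ccc(OCOC)c(OCOC)c2)c1OCOC | intermediate
14 | (2R)-1-[2,4-bis(methoxymethoxy)-3-(3-methylbut-2-en-1-yl)phenyl]-3-[3,4-bis(methoxymethoxy)phenyl]propane-1,2-diol (both C1 epimers) | CC(C)=CCc1c(OCOC)ccc(C(O)[C@H](O)Cc2ccc(OCOC)c(OCOC)c2)c1OCOC | intermediate
15 | (2R)-1-[2,4-bis(methoxymethoxy)-3-(3-methylbut-2-en-1-yl)phenyl]-3-[3,4-bis(methoxymethoxy)phenyl]-2-hydroxypropan-1-one | CC(C)=CCc1c(OCOC)ccc(C(=O)[C@H](O)Cc2ccc(OCOC)c(OCOC)c2)c1OCOC | intermediate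
16 | (2R)-1-[2,4-dihydroxy-3-(3-methylbut-2-en-1-yl)phenyl]-3-(3,4-dihydroxyphenyl)-2-hydroxypropan-1-one | CC(C)=CCc1c(O)ccc(C(=O)[C@H](O)Cc2ccc(O)c(O)c2)c1O | target

**Summary**

Total step count: 10 (steps 1–3 for the ring-A aldehyde, steps 4–6 for the ring-B carbamate, steps 7–10 after the union).
Longest linear sequence: 7 steps (1, 2, 3, 7, 8, 9, 10; the branch 4, 5, 6, 7, 8, 9, 10 is equally long).

Steps most likely to fail:

1. Step 7. The base may deprotonate ring B next to an OMOM group, or the benzylic CH2 with subsequent loss of the carbamate as a styrene, instead of the O–CH2 group; incomplete diamine complexation would also erode the enantiomeric purity. Fallback: the detour sets out from alcohol 10 and aldehyde 7 and comes back to the route at ketol 15, so steps 8 and 9 are not needed. Alcohol 10 is converted by an Appel reaction (CBr4, PPh3, CH2Cl2) into 4-(2-bromoethyl)-1,2-bis(methoxymethoxy)benzene F1. Its Grignard reagent {2-[3,4-bis(methoxymethoxy)phenyl]ethyl}magnesium bromide F2 (Mg, THF) is added to aldehyde 7 and forms the same C1–C2 bond, giving the racemic carbinol 1-[2,4-bis(methoxymethoxy)-3-(3-methylbut-2-en-1-yl)phenyl]-3-[3,4-bis(methoxymethoxy)phenyl]propan-1-ol F3. Dess–Martin oxidation gives the ketone 1-[2,4-bis(methoxymethoxy)-3-(3-methylbut-2-en-1-yl)phenyl]-3-[3,4-bis(methoxymethoxy)phenyl]propan-1-one F4. Its sodium (Z)-enolate F5 (NaHMDS, THF, −78 °C) is hydroxylated with an enantiopure (camphorylsulfonyl)oxaziridine to give 15. The (−)-reagent is expected to give the R ketol, by analogy with the usual sense for Z-enolates of aryl ketones; the antipodal reagent is equally available.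

2. Step 9. DDQ may abstract hydride from the allylic–benzylic CH2 of the prenyl group, or the acidic hydroquinone by-product may ionise the electron-rich benzylic carbinol, instead of clean dehydrogenation at C1. Fallback: the detour sets out from adduct 13 and comes back at target 16, and it differentiates the two oxygens by protecting groups instead of by oxidant selectivity. The C1–OH of 13 is silylated (TIPSOTf, 2,6-lutidine) to the triisopropylsilyl ether F6, TIPS being chosen to resist O→O migration. The carbamate is cleaved with LiAlH4 to the C2 alcohol F7, which is protected as the methoxymethyl ether F8 (MOMCl, i-Pr2NEt). TBAF then frees the C1 carbinol F9, and Dess–Martin oxidation gives (2R)-1-[2,4-bis(methoxymethoxy)-3-(3-methylbut-2-en-1-yl)phenyl]-3-[3,4-bis(methoxymethoxy)phenyl]-2-(methoxymethoxy)propan-1-one F10. Under the conditions of step 10, F10 should lose all five MOM groups and give 16.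

3. Step 3. The base may remove a proton from the doubly activated (benzylic and allylic) CH2 of the prenyl group instead of the ring position, leading to side-chain substitution and olefin migration. Fallback: the detour sets out from bis-MOM ether 2 and comes back at aryllithium 5, which is generated by halogen–lithium exchange instead of deprotonation. Compound 2 is brominated (NBS, MeCN, 0 °C) para to one OMOM group to give 1-bromo-2,4-bis(methoxymethoxy)benzene F11. Deprotonation between the two OMOM groups with LiTMP (THF, −78 °C) gives [3-bromo-2,6-bis(methoxymethoxy)phenyl]lithium F12, and copper-catalysed allylation with prenyl bromide gives 1-bromo-2,4-bis(methoxymethoxy)-3-(3-methylbut-2-en-1-yl)benzene F13. Bromine–lithium exchange (n-BuLi, THF, −78 °C), which is much faster than any C–H deprotonation, gives 5, and DMF then leads to 7 as in step 3.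

**Further compounds**

F1 | step 7 | 4-(2-bromoethyl)-1,2-bis(methoxymethoxy)benzene | BrCCc1ccc(OCOC)c(OCOC)c1
F2 | step 7 | {2-[3,4-bis(methoxymethoxy)phenyl]ethyl}magnesium bromide | Br[Mg]CCc1ccc(OCOC)c(OCOC)c1
F3 | step 7 | rac-1-[2,4-bis(methoxymethoxy)-3-(3-methylbut-2-en-1-yl)phenyl]-3-[3,4-bis(methoxymethoxy)phenyl]propan-1-ol | CC(C)=CCc1c(OCOC)ccc(C(O)CCc2ccc(OCOC)c(OCOC)c2)c1OCOC
F4 | step 7 | 1-[2,4-bis(methoxymethoxy)-3-(3-methylbut-2-en-1-yl)phenyl]-3-[3,4-bis(methoxymethoxy)phenyl]propan-1-one | CC(C)=CCc1c(OCOC)ccc(C(=O)CCc2ccc(OCOC)c(OCOC)c2)c1OCOC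
F5 | step 7 | sodium (Z)-1-[2,4-bis(methoxymethoxy)-3-(3-methylbut-2-en-1-yl)phenyl]-3-[3,4-bis(methoxymethoxy)phenyl]prop-1-en-1-olate | CC(C)=CCc1c(OCOC)ccc(/C(O[Na])=C/Cc2ccc(OCOC)c(OCOC)c2)c1OCOC
F6 | step 9 | (2R)-1-[2,4-bis(methoxymethoxy)-3-(3-methylbut-2-en-1-yl)phenyl]-3-[3,4-bis(methoxymethoxy)phenyl]-1-[(triisopropylsilyl)oxy]propan-2-yl N,N-di(propan-2-yl)carbamate (both C1 epimers) | CC(C)=CCc1c(OCOC)ccc(C(O[Si](C(C)C)(C(C)C)C(C)C)[C@H](OC(=O)N(C(C)C)C(C)C)Cc2ccc(OCOC)c(OCOC)c2)c1OCOC
F7 | step 9 | (2R)-1-[2,4-bis(methoxymethoxy)-3-(3-methylbut-2-en-1-yl)phenyl]-3-[3,4-bis(methoxymethoxy)phenyl]-1-[(triisopropylsilyl)oxy]propan-2-ol (both C1 epimers) | CC(C)=CCc1c(OCOC)ccc(C(O[Si](C(C)C)(C(C)C)C(C)C)[C@H](O)Cc2ccc(OCOC)c(OCOC)c2)c1OCOC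
F8 | step 9 | {(2R)-1-[2,4-bis(methoxymethoxy)-3-(3-methylbut-2-en-1-yl)phenyl]-3-[3,4-bis(methoxymethoxy)phenyl]-2-(methoxymethoxy)propoxy}triisopropylsilane (both C1 epimers) | CC(C)=CCc1c(OCOC)ccc(C(O[Si](C(C)C)(C(C)C)C(C)C)[C@H](OCOC)Cc2ccc(OCOC)c(OCOC)c2)c1OCOC
F9 | step 9 | (2R)-1-[2,4-bis(methoxymethoxy)-3-(3-methylbut-2-en-1-yl)phenyl]-3-[3,4-bis(methoxymethoxy)phenyl]-2-(methoxymethoxy)propan-1-ol (both C1 epimers) | CC(C)=CCc1c(OCOC)ccc(C(O)[C@H](OCOC)Cc2ccc(OCOC)c(OCOC)c2)c1OCOC
F10 | step 9 | (2R)-1-[2,4-bis(methoxymethoxy)-3-(3-methylbut-2-en-1-yl)phenyl]-3-[3,4-bis(methoxymethoxy)phenyl]-2-(methoxymethoxy)propan-1-one | CC(C)=CCc1c(OCOC)ccc(C(=O)[C@H](OCOC)Cc2ccc(OCOC)c(OCOC)c2)c1OCOC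
F11 | step 3 | 1-bromo-2,4-bis(methoxymethoxy)benzene | COCOc1ccc(Br)c(OCOC)c1
F12 | step 3 | [3-bromo-2,6-bis(methoxymethoxy)phenyl]lithium | COCOc1ccc(Br)c(OCOC)c1[Li]
F13 | step 3 | 1-bromo-2,4-bis(methoxymethoxy)-3-(3-methylbut-2-en-1-yl)benzene | COCOc1ccc(Br)c(OCOC)c1CC=C(C)C
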